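**Retrosynthetic overview**

- The strategy rests on the C3 methyl group and the C3–C3a bond of the 2,3-dihydrobenzofuran (ring O1–C2–C3–C3a–C7a). Together they are what 5-exo attack of a C3a aryl radical on the vinyl group of an O1–C2 allylic aryl ether leaves after hydrogen capture at the terminal CH2.
- The erythro side-chain diol is traced back to a 1-aryl-propane-1,2-dione (double asymmetric transfer hydrogenation), and the dione to the C5 aldehyde (acyl-anion addition, then oxidation).
- Key disconnection: C3–C3a, by tin-hydride aryl radical cyclisation of a 2-bromoaryl (S)-1-arylallyl ether. The dihydrofuran ring is the only ring formed in the route, and C2 controls C3.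
- O1–C2 is made by iridium-catalysed, branched-selective asymmetric allylic etherification of a 3,4-dimethoxycinnamyl carbonate with the phenoxide of 5-bromovanillin. The carbonate comes from (E)-3,4-dimethoxycinnamic acid.

Key step: step 5

Assumption: the (Sa,Sc,Sc) antipode of the phosphoramidite is taken to give the (S)-configured branched aryl ether from cinnamyl-type carbonates; if the first run shows the opposite sense, the (Ra,Rc,Rc) ligand is used with no other change.

**Route**

Step 1
Reactants: 1 (E)-3,4-dimethoxycinnamic acid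
Product: 2 methyl (E)-3-(3,4-dimethoxyphenyl)prop-2-enoate
Conditions: MeOH, H2SO4 (cat.), reflux
Reagents that add atoms: methanol (CO)
Why: Fischer esterification of an unhindered conjugated acid in excess methanol should give the ester needed for a clean 1,2-reduction.

Step 2
Reactants: 2 methyl (E)-3-(3,4-dimethoxyphenyl)prop-2-enoate
Product: 3 (E)-3-(3,4-dimethoxyphenyl)prop-2-en-1-ol
Conditions: i-Bu2AlH (2.3 equiv), CH2Cl2, −78 to 0 °C; aq. KNaC4H4O6 work-up
Reagents that add atoms: none
Why: Aluminium hydride reduction of an α,β-unsaturated ester with i-Bu2AlH delivers hydride 1,2 only, so the (E)-alkene should survive.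

Step 3
Reactants: 3 (E)-3-(3,4-dimethoxyphenyl)prop-2-en-1-ol
Product: 4 (E)-3-(3,4-dimethoxyphenyl)prop-2-en-1-yl methyl carbonate
Conditions: ClCO2Me, pyridine, CH2Cl2, 0 °C
Reagents that add atoms: methyl chloroformate (COC(=O)Cl)
Why: O-acylation of a primary allylic alcohol with a chloroformate installs the carbonate leaving group used in iridium-catalysed allylic substitution.

Step 4
Reactants: 4 (E)-3-(3,4-dimethoxyphenyl)prop-2-en-1-yl methyl carbonate; 5 3-bromo-4-hydroxy-5-methoxybenzaldehyde (5-bromovanillin)
Product: 7 3-bromo-4-{[(1S)-1-(3,4-dimethoxyphenyl)prop-2-en-1-yl]oxy}-5-methoxybenzaldehyde, via sodium phenoxide 6 (not isolated)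
Conditions: 5, NaH, THF, 0 °C; then 4, [Ir(cod)Cl]2 (2 mol%), O,O'-[(S)-1,1'-binaphthyl-2,2'-diyl] N,N-bis[(S)-1-phenylethyl]phosphoramidite (4 mol%, pre-activated with n-PrNH2 at 50 °C, volatiles removed), THF, 25–40 °C
Reagents that add atoms: none
Why: In this iridium-catalysed asymmetric allylic etherification the cyclometalated iridium–phosphoramidite complex ionises the linear carbonate to an allyliridium intermediate, which the phenoxide attacks at the aryl-bearing terminus, so the branched ether should form with the C2 stereocentre set by the ligand; both ortho positions and the para position of the phenoxide are blocked, which excludes C-allylation and later Claisen migration.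

Step 5
Reactants: 7 3-bromo-4-{[(1S)-1-(3,4-dimethoxyphenyl)prop-2-en-1-yl]oxy}-5-methoxybenzaldehyde
Product: 8 (2S,3S)-2-(3,4-dimethoxyphenyl)-7-methoxy-3-methyl-2,3-dihydro-1-benzofuran-5-carbaldehyde
Conditions: Bu3SnH (1.3 equiv), AIBN (0.15 equiv), degassed PhH, 80 °C, 0.04 M in 7
Reagents that add atoms: none
Why: Bu3Sn• abstracts bromine from 7 to give the C3a aryl radical, which adds to the internal vinyl carbon and forms C3–C3a; the primary radical so formed takes hydrogen from Bu3SnH, becomes the C3 methyl and regenerates Bu3Sn• (radical chain). The closest known reaction type is the tin-hydride cyclisation of 2-bromoaryl allyl ethers, including 1-aryl-substituted ones, to 3-methyl-2,3-dihydrobenzofurans. The dihydrofuran ring closes in the 5-exo-trig mode, which for an o-allyloxyaryl radical should be far faster than hydrogen transfer to the aryl radical at this stannane concentration. The new stereocentre C3 is controlled by the pre-set C2: in the chair-like transition state the C2 aryl group sits pseudo-equatorial, anti to the developing C3–CH2 bond, which should give the 2,3-trans (2S,3S) isomer while C2 itself is untouched. The step needs cyclisation before reduction and trapping of the primary radical before neophyl-type ring expansion to a chroman; the short tether secures the first and the stannane present in slight excess from the start secures the second. Bu3SnH is preferred to a silane because stannyl radical addition to the formyl C=O is reversible, so the aldehyde is expected to survive.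

Step 6
Reactants: 8 (2S,3S)-2-(3,4-dimethoxyphenyl)-7-methoxy-3-methyl-2,3-dihydro-1-benzofuran-5-carbaldehyde
Product: 10 1-[(2S,3S)-2-(3,4-dimethoxyphenyl)-7-methoxy-3-methyl-2,3-dihydro-1-benzofuran-5-yl]-1-hydroxypropan-2-one (both carbinol epimers), via ethoxyvinyl carbinol 9 (not isolated)
Conditions: CH2=CHOEt, t-BuLi, THF, −78 to 0 °C; then 8, THF, −78 °C; then 1 M HCl, THF, 0 °C
Reagents that add atoms: ethyl vinyl ether (C=COCC); water (O)
Why: 1-Ethoxyvinyllithium acts as an acetyl anion equivalent in 1,2-addition to the aromatic aldehyde, and brief dilute-acid hydrolysis of the enol ether should unmask the methyl ketone (nucleophilic acylation) without disturbing the trans-dihydrobenzofuran; the carbinol configuration is irrelevant because it is erased in step 7.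

Step 7
Reactants: 10 1-[(2S,3S)-2-(3,4-dimethoxyphenyl)-7-methoxy-3-methyl-2,3-dihydro-1-benzofuran-5-yl]-1-hydroxypropan-2-one
Product: 11 1-[(2S,3S)-2-(3,4-dimethoxyphenyl)-7-methoxy-3-methyl-2,3-dihydro-1-benzofuran-5-yl]propane-1,2-dione
Conditions: Dess–Martin periodinane, CH2Cl2, 0 °C to rt
Reagents that add atoms: none
Why: Dess–Martin oxidation of a secondary benzylic α-ketol gives the 1,2-diketone under near-neutral conditions, so both epimers of 10 converge and the benzylic ring positions are not oxidised.

Step 8
Reactants: 11 1-[(2S,3S)-2-(3,4-dimethoxyphenyl)-7-methoxy-3-methyl-2,3-dihydro-1-benzofuran-5-yl]propane-1,2-dione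
Product: 13 (1S,2R)-1-[(2S,3S)-2-(3,4-dimethoxyphenyl)-7-methoxy-3-methyl-2,3-dihydro-1-benzofuran-5-yl]propane-1,2-diol, via 2-hydroxy ketone 12 (not isolated)
Conditions: RuCl[(R,R)-TsDPEN](p-cymene) (1 mol%), HCO2H/Et3N (5:2), DMF, 40 °C
Reagents that add atoms: none
Why: In this Noyori–Ikariya asymmetric transfer hydrogenation of a 1-aryl-propane-1,2-dione the (R,R)-ruthenium hydride should first reduce the more electrophilic acetyl carbonyl to the (R)-carbinol 12 and then the aryl ketone to the (S)-benzylic carbinol, both through the six-membered N–H/Ru–H transition state with the same facial sense, which corresponds to the anti (erythro) diol known for this substrate class; the remote ring stereocentres should not interfere.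

**Compound list**

1 | (E)-3,4-dimethoxycinnamic acid | COc1ccc(/C=C/C(=O)O)cc1OC | starting material
2 | methyl (E)-3-(3,4-dimethoxyphenyl)prop-2-enoate | COC(=O)/C=C/c1ccc(OC)c(OC)c1 | intermediate
3 | (E)-3-(3,4-dimethoxyphenyl)prop-2-en-1-ol | OC/C=C/c1ccc(OC)c(OC)c1 | intermediate
4 | (E)-3-(3,4-dimethoxyphenyl)prop-2-en-1-yl methyl carbonate | COC(=O)OC/C=C/c1ccc(OC)c(OC)c1 | intermediate
5 | 3-bromo-4-hydroxy-5-methoxybenzaldehyde (5-bromovanillin) | O=Cc1cc(Br)c(O)c(OC)c1 | starting material
6 | sodium 2-bromo-4-formyl-6-methoxyphenolate | [Na+].[O-]c1c(Br)cc(C=O)cc1OC | intermediate (not isolated)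
7 | 3-bromo-4-{[(1S)-1-(3,4-dimethoxyphenyl)prop-2-en-1-yl]oxy}-5-methoxybenzaldehyde | COc1ccc([C@@H](Oc2c(Br)cc(C=O)cc2OC)C=C)cc1OC | intermediate
8 | (2S,3S)-2-(3,4-dimethoxyphenyl)-7-methoxy-3-methyl-2,3-dihydro-1-benzofuran-5-carbaldehyde | COc1ccc([C@H]2Oc3c(OC)cc(C=O)cc3[C@@H]2C)cc1OC | intermediate
9 | 1-[(2S,3S)-2-(3,4-dimethoxyphenyl)-7-methoxy-3-methyl-2,3-dihydro-1-benzofuran-5-yl]-2-ethoxyprop-2-en-1-ol (both carbinol epimers) | COc1ccc([C@H]2Oc3c(OC)cc(C(O)C(=C)OCC)cc3[C@@H]2C)cc1OC | intermediate (not isolated)
10 | 1-[(2S,3S)-2-(3,4-dimethoxyphenyl)-7-methoxy-3-methyl-2,3-dihydro-1-benzofuran-5-yl]-1-hydroxypropan-2-one (both carbinol epimers) | COc1ccc([C@H]2Oc3c(OC)cc(C(O)C(C)=O)cc3[C@@H]2C)cc1OC | intermediate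
11 | 1-[(2S,3S)-2-(3,4-dimethoxyphenyl)-7-methoxy-3-methyl-2,3-dihydro-1-benzofuran-5-yl]propane-1,2-dione | COc1ccc([C@H]2Oc3c(OC)cc(C(=O)C(C)=O)cc3[C@@H]2C)cc1OC | intermediate
12 | (2R)-1-[(2S,3S)-2-(3,4-dimethoxyphenyl)-7-methoxy-3-methyl-2,3-dihydro-1-benzofuran-5-yl]-2-hydroxypropan-1-one | COc1ccc([C@H]2Oc3c(OC)cc(C(=O)[C@@H](C)O)cc3[C@@H]2C)cc1OC | intermediate (not isolated)
13 | (1S,2R)-1-[(2S,3S)-2-(3,4-dimethoxyphenyl)-7-methoxy-3-methyl-2,3-dihydro-1-benzofuran-5-yl]propane-1,2-diol | COc1ccc([C@H]2Oc3c(OC)cc([C@H](O)[C@@H](C)O)cc3[C@@H]2C)cc1OC | target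

**Step count**

Total steps: 8. Longest linear sequence: 8 steps (1 to 13); the second fragment, 5, is used as purchased.

**Steps most likely to fail**

Step 4 (allylic etherification). The doubly ortho-substituted, electron-poor phenoxide may attack the allyliridium intermediate slowly. The electron-rich branched ether may also re-ionise, which would leak material to the linear ether and erode the enantiomeric purity at C2.

The fallback sets out from 5 and comes back to the route at 7. Purchased 3-chloro-1-(3,4-dimethoxyphenyl)propan-1-one (COc1ccc(C(=O)CCCl)cc1OC) would be reduced with BH3·SMe2 and (S)-2-methyl-CBS-oxazaborolidine (10 mol%) in THF at −20 °C (Corey–Bakshi–Shibata reduction) to (R)-3-chloro-1-(3,4-dimethoxyphenyl)propan-1-ol F1. Mitsunobu coupling of F1 with 5 (PPh3, DIAD, toluene, −20 to 0 °C) should give, with inversion, 3-bromo-4-{[(1S)-3-chloro-1-(3,4-dimethoxyphenyl)propyl]oxy}-5-methoxybenzaldehyde F2; because this alcohol is not allylic, no SN2' path is open. Finkelstein exchange (NaI, butan-2-one, reflux) would give 3-bromo-4-{[(1S)-1-(3,4-dimethoxyphenyl)-3-iodopropyl]oxy}-5-methoxybenzaldehyde F3. E2 elimination with t-BuOK in THF at 0 °C should then unveil the vinyl group and deliver 7.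

Step 5 (radical cyclisation). The chain-carrying radical may attack the formyl group, or the chain may stall through formyl-derived radicals. The trans preference at C3 may also be incomplete at 80 °C, in which case the cis isomer would have to be removed by chromatography.

The fallback sets out from 7 and comes back at 8, taking the aldehyde out of the radical step by a redox detour. NaBH4 in MeOH/THF at 0 °C would give (3-bromo-4-{[(1S)-1-(3,4-dimethoxyphenyl)prop-2-en-1-yl]oxy}-5-methoxyphenyl)methanol F4. The same Bu3SnH/AIBN cyclisation (PhH, 80 °C) on this alcohol should give [(2S,3S)-2-(3,4-dimethoxyphenyl)-7-methoxy-3-methyl-2,3-dihydro-1-benzofuran-5-yl]methanol F5, on which the crystalline or chromatographic separation of the trans isomer can also be attempted. Benzylic oxidation with MnO2 in CH2Cl2 at room temperature would return 8.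

Step 8 (double transfer hydrogenation). The second reduction, of the electron-rich aryl ketone, may be slow or only weakly selective, so that the syn diol forms alongside the anti diol, or hydroxy ketone 12 may epimerise before it is reduced.

The fallback sets out from 11 and comes back at 13. The transfer hydrogenation would be run at 10 °C with the same catalyst and stopped at the (R)-2-hydroxy ketone 12, which is isolated. Its ketone would then be reduced with Zn(BH4)2 in Et2O at −20 °C; hydride delivery to the zinc chelate of the α-hydroxy ketone, anti to the methyl group, is the established route to anti (erythro) 1,2-diols and should give 13.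

**Further compounds**

F1 | step 4 | (R)-3-chloro-1-(3,4-dimethoxyphenyl)propan-1-ol | COc1ccc([C@H](O)CCCl)cc1OC
F2 | step 4 | 3-bromo-4-{[(1S)-3-chloro-1-(3,4-dimethoxyphenyl)propyl]oxy}-5-methoxybenzaldehyde | COc1ccc([C@@H](Oc2c(Br)cc(C=O)cc2OC)CCCl)cc1OC
F3 | step 4 | 3-bromo-4-{[(1S)-1-(3,4-dimethoxyphenyl)-3-iodopropyl]oxy}-5-methoxybenzaldehyde | COc1ccc([C@@H](Oc2c(Br)cc(C=O)cc2OC)CCI)cc1OC
F4 | step 5 | (3-bromo-4-{[(1S)-1-(3,4-dimethoxyphenyl)prop-2-en-1-yl]oxy}-5-methoxyphenyl)methanol | COc1ccc([C@@H](Oc2c(Br)cc(CO)cc2OC)C=C)cc1OC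
F5 | step 5 | [(2S,3S)-2-(3,4-dimethoxyphenyl)-7-methoxy-3-methyl-2,3-dihydro-1-benzofuran-5-yl]methanol | COc1ccc([C@H]2Oc3c(OC)cc(CO)cc3[C@@H]2C)cc1OC
F0 | step 8 | none | none
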